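The plan hinges on forming O20–C21 by reductive etherification, which closes the oxepane (O20, C21, C11, C13, C14, C15, C17) onto the cyclohexane (C10, C11, C21–C24). In one operation the C17 tertiary carbinol is joined to the C21 ketone, the seven-membered ring is closed and C21 is set; the step exploits quaternary C11, whose axial methyl C12 sends hydride to the opposite face of the ring. The precursor is a seco diketone (C15 and C21 ketones, C17–OH, C10 acetate, C24 silyl ether) carved from (R)-Wieland–Miescher ketone by enone cleavage. A cis-decalin enol triflate (C1–C8, C27–C33), made by an intramolecular Diels–Alder reaction, is attached at C8–C9 by B-alkyl Suzuki coupling.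

Key step: step 14

Remarks on the chemistry:
- Atoms carry the numbers of their order in the target SMILES (C1 to O34); ring A is C2–C7, ring B is C5, C6, C27, C30, C31, C32.
- C15 is carried from 20 to 41 as a mixture of carbinol epimers, and C7 in 30–37 as formed, because both centres are erased later (steps 32 and 29).
- In step 22 the catalyst antipode that exposes the enone face leading to 29 is used.
- Isopropenyl- and vinylmagnesium bromide are taken as purchased solutions; 24 and 25 are taken as purchasable.

Step 1
Reactants: 1 2-methylcyclohexane-1,3-dione; 2 methyl vinyl ketone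
Product: 3 2-methyl-2-(3-oxobutyl)cyclohexane-1,3-dione
Conditions: H2O, AcOH (cat.), hydroquinone (cat.), 75 °C
Reagents that add atoms: none
Why: Michael addition of the enolised 1,3-dione to the vinyl ketone should give the achiral triketone.

Step 2
Reactants: 3 2-methyl-2-(3-oxobutyl)cyclohexane-1,3-dione
Product: 4 (R)-Wieland–Miescher ketone
Conditions: D-proline (5 mol%), DMSO, 25 °C; recrystallisation
Reagents that add atoms: none
Why: In this Hajos–Parrish–Eder–Sauer–Wiechert aldol condensation the D-proline enamine of the side-chain ketone should select one of the two enantiotopic ring carbonyls (it becomes C21, the other stays as the C10 ketone), which sets quaternary C11, and recrystallisation is expected to upgrade the optical purity.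

Step 3
Reactants: 4 (R)-Wieland–Miescher ketone
Product: 5 enone-dithiolane of 4 (spiro 1,3-dithiolane at the enone carbonyl, the future C15; C10 ketone free)
Conditions: HSCH2CH2SH (1.05 equiv), p-TsOH (cat.), AcOH, 25 °C
Reagents that add atoms: ethane-1,2-dithiol, SCCS
Why: Acid-catalysed thioketalisation of this enedione takes the conjugated carbonyl in preference to the hindered saturated C10 ketone, which frees C10 for regiodefined enolate chemistry.

Step 4
Reactants: 5 enone-dithiolane of 4
Product: 6 C24-methyl ketone (both C24 epimers)
Conditions: LiN(i-Pr)2, THF, −78 °C; MeI, −78 → −20 °C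
Reagents that add atoms: iodomethane, CI
Why: Enolate C-alkylation can occur only at C24, because C11 is quaternary and the enone is masked, and the C24 epimers are used together since the centre is made planar again in step 5.

Step 5
Reactants: 6 C24-methyl ketone
Product: 7 C24 tertiary α-hydroxy ketone (C24 methyl cis to C12, hydroxyl trans)
Conditions: KN(SiMe3)2, THF, −78 °C; 2-(benzenesulfonyl)-3-phenyloxaziridine, −78 °C; aq NH4Cl
Reagents that add atoms: 2-(benzenesulfonyl)-3-phenyloxaziridine, O=S(=O)(c1ccccc1)N1OC1c1ccccc1
Why: In this oxaziridine enolate hydroxylation the tetrasubstituted enolate should be oxidised on the face opposite the axial C12 methyl, which places the C24 oxygen trans and the C24 methyl cis to C12, while sulfide oxidation is slow at this temperature.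

Step 6
Reactants: 7 C24 tertiary α-hydroxy ketone
Product: 8 C10,C24 trans-diol (C10 hydroxyl cis to C12)
Conditions: NaBH4, MeOH–THF, 0 → 25 °C
Reagents that add atoms: none
Why: In this borohydride reduction hydride should enter axially at C10, opposite the two syn-axial methyls C12 and C25, to give the equatorial alcohol, a centre that is oxidised again in step 17.

Step 7
Reactants: 8 C10,C24 trans-diol
Product: 9 C10 acetate (C24 tertiary alcohol free)
Conditions: Ac2O, DMAP, pyridine, 50 °C
Reagents that add atoms: acetic anhydride, CC(=O)OC(C)=O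
Why: DMAP-catalysed acylation distinguishes the secondary C10 hydroxyl from the tertiary C24 hydroxyl, and an acetate is chosen because it cannot serve as an oxygen nucleophile toward C15 in step 14 and can later be removed beside a silyl ether.

Step 8
Reactants: 9 C10 acetate
Product: 10 C10 acetate C24 triethylsilyl ether
Conditions: Et3SiOTf, 2,6-lutidine, CH2Cl2, 0 → 25 °C
Reagents that add atoms: triethylsilyl trifluoromethanesulfonate, CC[Si](CC)(CC)OS(=O)(=O)C(F)(F)F
Why: Silyl triflate silylation should cap the hindered tertiary C24 hydroxyl without acyl migration, so that it stays silent in step 14 and is released by fluoride at the end.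

Step 9
Reactants: 10 C10 acetate C24 triethylsilyl ether
Product: 11 enone (dithiolane removed; C10 acetate, C24 triethylsilyl ether)
Conditions: MeI (excess), CaCO3, MeCN–H2O (4:1), 60 °C
Reagents that add atoms: water, O
Why: S-Alkylative hydrolysis of the dithiolane (double S-methylation, then water) regenerates the enone under buffered, non-oxidising conditions that acetate and silyl ether should tolerate.

Step 10
Reactants: 11 enone
Product: 12 seco keto acid (C21 ketone, C15 carboxylic acid)
Conditions: O3, CH2Cl2–MeOH, −78 °C; then H2O2, aq NaHCO3, 0 → 25 °C; acidify to pH 3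
Reagents that add atoms: ozone, [O-][O+]=O; hydrogen peroxide, OO
Why: Ozonolysis of the enone C=C with oxidative work-up should give the C21 ketone and, after oxidative decarboxylation of the α-keto acid stage, the C15 acid shortened by the enone α-carbon.

Step 11
Reactants: 12 seco keto acid
Product: 13 six-membered enol lactone (O–C21=C22, lactone carbonyl C15)
Conditions: Ac2O, NaOAc, 120 °C
Reagents that add atoms: none
Why: Dehydrative enol lactonisation of the 5-oxo acid can give only one enol lactone because C21 enolises solely toward C22, which masks the C21 ketone and activates C15 at once.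

Step 12
Reactants: 13 six-membered enol lactone
Product: 14 isopropenyl diketone (C21 ketone; C15 ketone bearing the C17 isopropenyl group)
Conditions: CH2=C(CH3)MgBr (1.05 equiv), THF, −78 °C; aq NH4Cl at −78 °C
Reagents that add atoms: isopropenylmagnesium bromide, CC(=C)[Mg]Br
Why: In this Grignard addition to an enol lactone (first stage of a Fujimoto–Belleau sequence) the tetrahedral magnesium alkoxide should persist at low temperature and open on work-up to the C21 ketone and the C15 enone, the hindered C10 acetate being far less electrophilic.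

Step 13
Reactants: 14 isopropenyl diketone
Product: 16 seco keto alcohol (C21 ketone; C15 ketone; C17 carbinol; C10 acetate; C24 triethylsilyl ether), via tertiary hydroperoxide 15 (not isolated)
Conditions: Mn(dpm)3 (5 mol%), PhSiH3, O2 (1 atm), i-PrOH–CH2Cl2, 0 °C; then P(OEt)3
Reagents that add atoms: dioxygen, O=O
Why: In this Mukaiyama-type hydration a metal hydride transfers a hydrogen atom to the terminal CH2 of the enone, the tertiary C17 radical next to C15=O is trapped by O2 and the phosphite reduces the hydroperoxide, so the C17 carbinol forms without a new stereocentre.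

Step 14
Reactants: 16 seco keto alcohol
Product: 19 trans-fused oxepanone (C15 ketone; C10 acetate; C24 triethylsilyl ether), via seven-membered hemiketal 17 (not isolated), via oxocarbenium triflate 18 (not isolated)
Conditions: Me3SiOTf (1.1 equiv), Et3SiH (5 equiv), CH2Cl2, −78 → −40 °C; aq NaHCO3
Reagents that add atoms: none
Why: The C17 hydroxyl adds to the activated C21 ketone in a 7-exo-trig closure to give hemiketal 17, the silyl triflate ionises it to the endocyclic oxocarbenium ion 18, and the silane delivers hydride to C21, so the O20–C21 bond and the oxepane ring are made in one flask. The closest known reaction type is the silane–silyl triflate reductive cyclisation of hydroxy ketones to cyclic ethers, which is established for oxepanes. The new C21 stereocentre is controlled by the chair cyclohexyl oxocarbenium ion: hydride should enter axially, anti to the axial C12 methyl on quaternary C11, so that H21 ends trans to C12 and O20 equatorial, which is the trans ring fusion of the target. The step needs reaction at C21 and not at C15, and this is secured because the carbinol cannot close a ring onto the adjacent C15 carbonyl, C10 carries a non-nucleophilic acetate, and the C24 silyl ether could bridge to C21 only through a bridgehead oxocarbenium ion. Low temperature is used so that an acyloin shift of the C15/C17 ketol and loss of the silyl group stay slower than ring closure.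

Step 15
Reactants: 19 trans-fused oxepanone
Product: 20 C10,C15 diol (C24 triethylsilyl ether)
Conditions: LiAlH4, THF, 0 °C
Reagents that add atoms: none
Why: Hydride reduction masks the C15 ketone as a carbinol (either epimer, re-oxidised in step 32) and cleaves the C10 acetate in the same operation.

Step 16
Reactants: 20 C10,C15 diol
Product: 21 C15 triethylsilyl ether (C10 alcohol free)
Conditions: Et3SiCl, imidazole, DMF, 0 → 25 °C
Reagents that add atoms: chlorotriethylsilane, CC[Si](Cl)(CC)CC
Why: Silylation with the silyl chloride should distinguish the two secondary alcohols by hindrance, since the C15 hydroxyl reacts while the C10 hydroxyl between the fully substituted C11 and C24 does not.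

Step 17
Reactants: 21 C15 triethylsilyl ether
Product: 22 C10 ketone (C15 and C24 triethylsilyl ethers)
Conditions: Dess–Martin periodinane, NaHCO3, CH2Cl2, 25 °C
Reagents that add atoms: none
Why: Dess–Martin oxidation should convert the remaining C10 alcohol into the non-enolisable ketone under buffered conditions that silyl ethers tolerate.

Step 18
Reactants: 22 C10 ketone
Product: 23 C10 exocyclic methylene (C9 installed)
Conditions: Ph3PCH3Br, KOt-Bu, toluene, 100 °C
Reagents that add atoms: methyltriphenylphosphonium bromide, C[P+](c1ccccc1)(c1ccccc1)c1ccccc1.[Br-]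
Why: Wittig methylenation with potassium tert-butoxide in hot toluene is the established way to methylenate non-enolisable ketones flanked by fully substituted carbons, and the silyl ether at C24 rules out a ketol shift.

Step 19
Reactants: 24 methyl 4,4-dimethyl-5-oxopentanoate; 25 diethyl (2-methylprop-2-en-1-yl)phosphonate
Product: 26 methyl (5E)-4,4,7-trimethylocta-5,7-dienoate
Conditions: 25, KN(SiMe3)2, THF, −78 °C; then 24, −78 → 25 °C
Reagents that add atoms: none
Why: Horner–Wadsworth–Emmons-type olefination with the allylic phosphonate anion should convert the neopentyl aldehyde into the (E)-1,3-diene, the quaternary α-carbon favouring E and the ester being inert at low temperature.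

Step 20
Reactants: 26 methyl (5E)-4,4,7-trimethylocta-5,7-dienoate
Product: 27 (5E)-N-methoxy-N,4,4,7-tetramethylocta-5,7-dienamide
Conditions: MeNHOMe·HCl, i-PrMgCl, THF, −20 °C
Reagents that add atoms: N,O-dimethylhydroxylamine hydrochloride, CNOC.Cl
Why: Aminolysis of the ester by the magnesium amide of N,O-dimethylhydroxylamine should give the Weinreb amide without touching the diene.

Step 21
Reactants: 27 (5E)-N-methoxy-N,4,4,7-tetramethylocta-5,7-dienamide
Product: 28 (7E)-6,6,9-trimethyldeca-1,7,9-trien-3-one
Conditions: CH2=CHMgBr, THF, −78 → 0 °C; inverse quench into cold 1 M HCl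
Reagents that add atoms: vinylmagnesium bromide, C=C[Mg]Br
Why: In this Weinreb ketone synthesis the chelated tetrahedral adduct prevents over-addition and the acidic inverse quench protonates the released amine before it can add to the vinyl ketone, which is used at once.

Step 22
Reactants: 28 (7E)-6,6,9-trimethyldeca-1,7,9-trien-3-one
Product: 29 cis-fused octalone, cis-4,4,6-trimethyl-3,4,4a,7,8,8a-hexahydronaphthalen-1(2H)-one (C32 ketone, C7=C2 alkene, H5 and H6 syn)
Conditions: 3,3-diphenyl-1-(o-tolyl)tetrahydro-1H,3H-pyrrolo[1,2-c][1,3,2]oxazaborole (20 mol%; the antipode that furnishes 29), Tf2NH (18 mol%), CH2Cl2, −78 → −20 °C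
Reagents that add atoms: none
Why: In this enantioselective Lewis-acid-catalysed intramolecular Diels–Alder reaction of a 1,7,9-decatrien-3-one the bound vinyl ketone should react through the endo transition state with the tether carbonyl under the (E)-diene, which gives the cis ring fusion, while the chiral oxazaborolidinium ion selects the enone face and so the absolute configuration at C5 and C6.

Step 23
Reactants: 29 cis-fused octalone
Product: 32 C8 hydroxy C32 ketone (C8 on C7; C1 methyl on C2 cis to C27 and C32), via endocyclic ene adduct 30 (not isolated), via exocyclic ene adduct 31 (not isolated)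
Conditions: (CH2O)n, Me2AlCl, CH2Cl2, −78 → 0 °C; aqueous work-up, silica plug; then [Ir(cod)(PCy3)(py)]PF6 (5 mol%), H2 (1 atm), CH2Cl2, 25 °C
Reagents that add atoms: paraformaldehyde (reacting as formaldehyde), C=O
Why: The Lewis-acid-promoted carbonyl-ene reaction should attach C8 to the less substituted alkene carbon C7 from the face opposite C27, and the hydroxyl-directed hydrogenation then adds hydrogen to C2 from that same face in either alkene isomer, so the C1 methyl ends cis to C27 and C32.

Step 24
Reactants: 32 C8 hydroxy C32 ketone
Product: 33 C32 methylene C8 alcohol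
Conditions: Cp2TiMe2 (3 equiv), toluene, 65 °C
Reagents that add atoms: dimethyltitanocene, [CH3-].[CH3-].[Ti+4].c1cc[cH-]c1.c1cc[cH-]c1
Why: Petasis methylenation converts the C32 ketone into the exocyclic alkene under neutral conditions that should not epimerise the adjacent ring-fusion centre C5, the excess reagent absorbing the free hydroxyl.

Step 25
Reactants: 33 C32 methylene C8 alcohol
Product: 34 C32 spiro-epoxide (oxygen cis to H5)
Conditions: mCPBA, NaHCO3, CH2Cl2, 0 °C
Reagents that add atoms: 3-chloroperbenzoic acid, OOC(=O)c1cccc(Cl)c1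
Why: Peracid epoxidation of the only alkene should occur on the face of H5 and H6, away from C7, which is axial on ring B, so the oxygen takes the configuration needed for O34.

Step 26
Reactants: 34 C32 spiro-epoxide
Product: 35 C8,C32 diol (C32 tertiary alcohol with oxygen cis to H5)
Conditions: LiAlH4, THF, 0 → 25 °C
Reagents that add atoms: none
Why: Hydride opens the epoxide at its unsubstituted CH2, which becomes the C33 methyl, and leaves the C32 configuration untouched.

Step 27
Reactants: 35 C8,C32 diol
Product: 36 bis(triethylsilyl) ether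
Conditions: Et3SiOTf (3 equiv), 2,6-lutidine, CH2Cl2, −78 → 0 °C
Reagents that add atoms: triethylsilyl trifluoromethanesulfonate, CC[Si](CC)(CC)OS(=O)(=O)C(F)(F)F
Why: Exhaustive silylation protects the tertiary C32 hydroxyl and puts on C8 a primary silyl ether that the next step converts directly.

Step 28
Reactants: 36 bis(triethylsilyl) ether
Product: 37 C8 aldehyde (C32 triethylsilyl ether)
Conditions: (COCl)2, DMSO, CH2Cl2, −78 → −30 °C; Et3N, −78 → 0 °C
Reagents that add atoms: none
Why: Swern oxidation of a primary triethylsilyl ether should give the C8 aldehyde directly while the tertiary silyl ether stays, so a free δ-hydroxy aldehyde that could close to a lactol is never formed.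

Step 29
Reactants: 37 C8 aldehyde
Product: 38 enol triflate (C7=C8, triflate oxygen cis to C2, C32 triethylsilyl ether)
Conditions: KN(SiMe3)2, THF, −78 °C; PhNTf2, −78 → 0 °C
Reagents that add atoms: N-phenylbis(trifluoromethanesulfonimide), O=S(=O)(N(c1ccccc1)S(=O)(=O)C(F)(F)F)C(F)(F)F
Why: O-Triflation of the enolate of the α,α-disubstituted aldehyde gives the exocyclic enol triflate, and the enolate oxygen is expected to lie on the C2 side, away from C6 with its quaternary C27 neighbour, which is the C7=C8 geometry of the target.

Step 30
Reactants: 23 C10 exocyclic methylene; 38 enol triflate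
Product: 40 tris(triethylsilyl) ether of the coupled skeleton (C15, C24 and C32 silyl ethers), via B-alkyl-9-BBN adduct 39 (not isolated)
Conditions: 23, 9-BBN dimer, THF, 65 °C; then 38, Pd(dppf)Cl2, AsPh3, Cs2CO3, DMF–THF–H2O, 25 → 50 °C
Reagents that add atoms: none
Why: In this hydroboration–B-alkyl Suzuki–Miyaura sequence the borane should add to the methylene from the face opposite the syn-axial C12 and C25 methyls, setting C10 with C9 equatorial, and the alkylborane then couples with the enol triflate with retention of the alkene geometry to form C8–C9.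

Step 31
Reactants: 40 tris(triethylsilyl) ether
Product: 41 triol (C15, C24 and C32 hydroxyls)
Conditions: Bu4NF, THF, 25 → 45 °C
Reagents that add atoms: none
Why: Fluoride desilylation removes the three silyl ethers under non-acidic conditions that should not isomerise the exocyclic C7=C8 alkene.

Step 32
Reactants: 41 triol
Product: 42 CNP0232921.1 (target)
Conditions: Dess–Martin periodinane, NaHCO3, CH2Cl2, 0 → 25 °C
Reagents that add atoms: none
Why: Dess–Martin oxidation can act only on the secondary C15 alcohol, since C24 and C32 are tertiary, and restores the oxepanone.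

Compound list
1 | 2-methylcyclohexane-1,3-dione | CC1C(=O)CCCC1=O | starting material
2 | methyl vinyl ketone (but-3-en-2-one) | CC(=O)C=C | starting material
3 | 2-methyl-2-(3-oxobutyl)cyclohexane-1,3-dione | CC(=O)CCC1(C)C(=O)CCCC1=O | intermediate
4 | (R)-Wieland–Miescher ketone, (R)-8a-methyl-3,4,8,8a-tetrahydronaphthalene-1,6(2H,7H)-dione | C[C@@]12CCC(=O)C=C1CCCC2=O | intermediate
5 | enone-dithiolane of 4 (spiro 1,3-dithiolane at the enone carbonyl, C10 ketone free) | C[C@@]12CCC3(SCCS3)C=C1CCCC2=O | intermediate
6 | C24-methyl ketone of 5 (both C24 epimers) | C[C@@]12CCC3(SCCS3)C=C1CCC(C)C2=O | intermediate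
7 | C24 tertiary α-hydroxy ketone (C24 methyl cis to C12) | C[C@@]12CCC3(SCCS3)C=C1CC[C@](C)(O)C2=O | intermediate
8 | C10,C24 trans-diol (C10 hydroxyl cis to C12) | C[C@@]12CCC3(SCCS3)C=C1CC[C@](C)(O)[C@H]2O | intermediate
9 | C10 acetate, C24 alcohol | C[C@@]12CCC3(SCCS3)C=C1CC[C@](C)(O)[C@H]2OC(C)=O | intermediate
10 | C10 acetate, C24 triethylsilyl ether (dithiolane) | C[C@@]12CCC3(SCCS3)C=C1CC[C@](C)(O[Si](CC)(CC)CC)[C@H]2OC(C)=O | intermediate
11 | enone with C10 acetate and C24 triethylsilyl ether | C[C@@]12CCC(=O)C=C1CC[C@](C)(O[Si](CC)(CC)CC)[C@H]2OC(C)=O | intermediate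
12 | seco keto acid (C21 ketone, C15 carboxylic acid) | OC(=O)CC[C@@]1(C)[C@H](OC(C)=O)[C@@](C)(O[Si](CC)(CC)CC)CCC1=O | intermediate
13 | six-membered enol lactone (O–C21=C22) | O=C1CC[C@@]2(C)[C@H](OC(C)=O)[C@@](C)(O[Si](CC)(CC)CC)CC=C2O1 | intermediate
14 | isopropenyl diketone (C21 ketone, C15 isopropenyl ketone) | CC(=C)C(=O)CC[C@@]1(C)[C@H](OC(C)=O)[C@@](C)(O[Si](CC)(CC)CC)CCC1=O | intermediate
15 | C17 tertiary hydroperoxide | CC(C)(OO)C(=O)CC[C@@]1(C)[C@H](OC(C)=O)[C@@](C)(O[Si](CC)(CC)CC)CCC1=O | intermediate
16 | seco keto alcohol (C21 ketone, C15 ketone, C17 carbinol, C10 acetate, C24 triethylsilyl ether) | CC(C)(O)C(=O)CC[C@@]1(C)[C@H](OC(C)=O)[C@@](C)(O[Si](CC)(CC)CC)CCC1=O | intermediate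
17 | seven-membered hemiketal at C21 | CC(=O)O[C@H]1[C@]2(C)CCC(=O)C(C)(C)OC2(O)CC[C@]1(C)O[Si](CC)(CC)CC | intermediate
18 | endocyclic oxocarbenium triflate (O20=C21) | CC(=O)O[C@H]1[C@]2(C)CCC(=O)C(C)(C)[O+]=C2CC[C@]1(C)O[Si](CC)(CC)CC.[O-]S(=O)(=O)C(F)(F)F | intermediate
19 | trans-fused oxepanone (C15 ketone, C10 acetate, C24 triethylsilyl ether; H21 trans to C12) | CC(=O)O[C@H]1[C@]2(C)CCC(=O)C(C)(C)O[C@H]2CC[C@]1(C)O[Si](CC)(CC)CC | intermediate
20 | C10,C15 diol, C24 triethylsilyl ether (C15 epimers) | O[C@H]1[C@]2(C)CCC(O)C(C)(C)O[C@H]2CC[C@]1(C)O[Si](CC)(CC)CC | intermediate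
21 | C15 and C24 triethylsilyl ethers, C10 alcohol | O[C@H]1[C@]2(C)CCC(O[Si](CC)(CC)CC)C(C)(C)O[C@H]2CC[C@]1(C)O[Si](CC)(CC)CC | intermediate
22 | C10 ketone, C15 and C24 triethylsilyl ethers | O=C1[C@]2(C)CCC(O[Si](CC)(CC)CC)C(C)(C)O[C@H]2CC[C@]1(C)O[Si](CC)(CC)CC | intermediate
23 | C10 exocyclic methylene (C9), C15 and C24 triethylsilyl ethers | C=C1[C@]2(C)CCC(O[Si](CC)(CC)CC)C(C)(C)O[C@H]2CC[C@]1(C)O[Si](CC)(CC)CC | intermediate
24 | methyl 4,4-dimethyl-5-oxopentanoate | COC(=O)CCC(C)(C)C=O | starting material
25 | diethyl (2-methylprop-2-en-1-yl)phosphonate | CCOP(=O)(OCC)CC(C)=C | starting material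
26 | methyl (5E)-4,4,7-trimethylocta-5,7-dienoate | COC(=O)CCC(C)(C)/C=C/C(C)=C | intermediate
27 | (5E)-N-methoxy-N,4,4,7-tetramethylocta-5,7-dienamide | CON(C)C(=O)CCC(C)(C)/C=C/C(C)=C | intermediate
28 | (7E)-6,6,9-trimethyldeca-1,7,9-trien-3-one | C=CC(=O)CCC(C)(C)/C=C/C(C)=C | intermediate
29 | cis-fused octalone (C32 ketone, C7=C2 alkene, H5 and H6 syn) | CC1=C[C@H]2C(C)(C)CCC(=O)[C@H]2CC1 | intermediate
30 | endocyclic ene adduct (C8 alcohol on C7, C2=C3 alkene) | CC1=CC[C@H]2[C@@H]([C@H]1CO)C(C)(C)CCC2=O | intermediate
31 | exocyclic ene adduct (C8 alcohol on C7, C2=C1 methylene) | C=C1CC[C@H]2[C@@H]([C@H]1CO)C(C)(C)CCC2=O | intermediate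
32 | C8 hydroxy C32 ketone (C1 methyl cis to C27 and C32) | C[C@@H]1CC[C@H]2[C@@H]([C@H]1CO)C(C)(C)CCC2=O | intermediate
33 | C32 methylene C8 alcohol | C[C@@H]1CC[C@H]2[C@@H]([C@H]1CO)C(C)(C)CCC2=C | intermediate
34 | C32 spiro-epoxide (oxygen cis to H5) | C[C@@H]1CC[C@H]2[C@@H]([C@H]1CO)C(C)(C)CC[C@@]23CO3 | intermediate
35 | C8,C32 diol | C[C@@H]1CC[C@H]2[C@@H]([C@H]1CO)C(C)(C)CC[C@]2(C)O | intermediate
36 | C8,C32 bis(triethylsilyl) ether | C[C@@H]1CC[C@H]2[C@@H]([C@H]1CO[Si](CC)(CC)CC)C(C)(C)CC[C@]2(C)O[Si](CC)(CC)CC | intermediate
37 | C8 aldehyde, C32 triethylsilyl ether | C[C@@H]1CC[C@H]2[C@@H]([C@H]1C=O)C(C)(C)CC[C@]2(C)O[Si](CC)(CC)CC | intermediate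
38 | enol triflate (C7=C8, triflate oxygen cis to C2), C32 triethylsilyl ether | C[C@@H]1CC[C@H]2[C@@H](/C1=C/OS(=O)(=O)C(F)(F)F)C(C)(C)CC[C@]2(C)O[Si](CC)(CC)CC | intermediate
39 | B-alkyl-9-BBN adduct of 23 (boron on C9, C10–H trans to C12 and C25) | B1(C[C@H]2[C@]3(C)CCC(O[Si](CC)(CC)CC)C(C)(C)O[C@H]3CC[C@]2(C)O[Si](CC)(CC)CC)C2CCCC1CCC2 | intermediate
40 | coupled skeleton as C15, C24, C32 tris(triethylsilyl) ether | C[C@@H]1CC[C@H]2[C@@H](/C1=C/C[C@H]1[C@]3(C)CCC(O[Si](CC)(CC)CC)C(C)(C)O[C@H]3CC[C@]1(C)O[Si](CC)(CC)CC)C(C)(C)CC[C@]2(C)O[Si](CC)(CC)CC | intermediate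
41 | C15, C24, C32 triol | C[C@@H]1CC[C@H]2[C@@H](/C1=C/C[C@H]1[C@]3(C)CCC(O)C(C)(C)O[C@H]3CC[C@]1(C)O)C(C)(C)CC[C@]2(C)O | intermediate
42 | CNP0232921.1 | C[C@@H]1CC[C@H]2[C@@H](/C1=C/C[C@H]1[C@]3(C)CCC(=O)C(C)(C)O[C@H]3CC[C@]1(C)O)C(C)(C)CC[C@]2(C)O | target

Total step count: 32. Longest linear sequence: 21 steps (steps 1–18, then 30–32); the left branch (steps 19–29) joins at step 30.

Steps most likely to fail

Step 14. Closure of a seven-membered hemiketal by a tertiary carbinol that sits next to a ketone may be slower than an acid-promoted acyloin shift of the C15/C17 ketol or loss of the C24 silyl group. The fallback sets out from 16 and replaces the oxocarbenium route by a thionium route. EtSH with Zn(OTf)2 in CH2Cl2 should convert the C21 cyclohexanone, the more reactive of the two ketones, into the C21 diethyl dithioketal F1. AgClO4 with NaHCO3 in MeNO2 then removes one ethylthio group, and the C17 hydroxyl closes onto the thionium ion to give the cyclic O,S-ketal F2. Ph3SnH with AIBN in hot toluene replaces the remaining sulfur by hydrogen through the C21 radical, which should take hydrogen axially, and the route is rejoined at 19.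

Step 22. Facial discrimination by the catalyst may be poor, and exo or uncatalysed cyclisation may compete, which would erode both optical purity and the cis ring fusion. The fallback sets out from 28 and separates enantiomers instead of inducing them. Cyclisation promoted by Et2AlCl in CH2Cl2 at low temperature gives the racemic cis-fused ketone F3. Condensation with (S)-1-amino-2-(methoxymethyl)pyrrolidine gives two diastereomeric hydrazones that are separated by chromatography, the one from the wanted enantiomer being the SAMP hydrazone F4. Two-phase hydrolysis with aqueous oxalic acid returns 29.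

Step 18. Attack of the ylide on a carbonyl flanked by the fully substituted C11 and C24 may be too slow, so that the ketone is recovered. The fallback sets out from 22 and uses addition followed by elimination. MeLi with CeCl3 in THF at −78 °C should add to give the C10 methyl carbinol F5. Burgess dehydration in warm benzene can only eliminate toward the new methyl, the sole carbon with β-hydrogens, and gives 23.

Further compounds
F1 | step 14 | C21 diethyl dithioketal of 16 | CC(C)(O)C(=O)CC[C@@]1(C)[C@H](OC(C)=O)[C@@](C)(O[Si](CC)(CC)CC)CCC1(SCC)SCC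
F2 | step 14 | cyclic O,S-ketal (C21 bearing O20 and ethylthio) | CC(=O)O[C@H]1[C@]2(C)CCC(=O)C(C)(C)OC2(SCC)CC[C@]1(C)O[Si](CC)(CC)CC
F3 | step 22 | racemic cis-fused ketone (both enantiomers of 29) | CC1=C[C@H]2C(C)(C)CCC(=O)[C@H]2CC1.CC1=C[C@@H]2C(C)(C)CCC(=O)[C@@H]2CC1
F4 | step 22 | SAMP hydrazone of 29 | CC1=C[C@H]2C(C)(C)CCC(=NN3CCC[C@H]3COC)[C@H]2CC1
F5 | step 18 | C10 methyl carbinol (C10 epimers) | CC1(O)[C@]2(C)CCC(O[Si](CC)(CC)CC)C(C)(C)O[C@H]2CC[C@]1(C)O[Si](CC)(CC)CC
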